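**Retrosynthetic overview**
- Target 21 comes from chromone dimethyl ether 20 by cleaving the C5 and C7 aryl methyl ethers.
- 20 comes from aryne 17 (made from silyl triflate 11) and octacos-2-ynoic acid 16. One operation forms C8a–O1, C4a–C4 and O1–C2, and the pyranone ring is the only ring formed.
- 11 comes from 2,6-dimethoxytoluene 1, whose benzene ring is carried through intact: two directed ortho-lithiations (C-methylation, then hydroxylation), bromination, silyl shift and triflation.
- 16 comes from 1-hexacosanol 12 by oxidation, dibromo-olefination and alkynylation with carboxylation.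
- Feature used: C4a and C8a are neighbouring carbons of the benzene ring that carry the C4 carbonyl and O1, and C5 to C8 are all substituted. A C4a≡C8a aryne can therefore accept O1 and C4 together, and the acid delivers O1, C4, C3, C2 and the C25 chain.

Key step: step 8

Remark: the target has no stereocentre, and the side chain is taken as unbranched n-pentacosyl as drawn.

**Step 1**
Reactants: 1 2,6-dimethoxytoluene
Product: 3 1,3-dimethoxy-2,4-dimethylbenzene, via aryllithium 2 (not isolated)
Conditions: n-BuLi, TMEDA, Et2O, 0 °C → rt; MeI, –78 °C → rt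
Reagents that add atoms: iodomethane, CI
Why: Directed ortho-metalation, in which a methoxy group steers n-BuLi/TMEDA to the ring C–H beside it in preference to a benzylic methyl hydrogen, followed by SN2 methylation of the aryllithium.

**Step 2**
Reactants: 3 1,3-dimethoxy-2,4-dimethylbenzene
Product: 6 2,4-dimethoxy-3,5-dimethylphenol, via aryllithium 4 (not isolated), via arylboronate 5 (not isolated)
Conditions: n-BuLi, TMEDA, Et2O, 0 °C → rt; B(OMe)3, –78 °C → rt; AcOH, 30% aq H2O2, 0 °C → rt
Reagents that add atoms: hydrogen peroxide, OO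
Why: A second directed ortho-metalation at the only ring C–H next to a methoxy group, then electrophilic borylation and boronate oxidation (1,2-aryl shift from boron to oxygen), should turn that C–H into C–OH.

**Step 3**
Reactants: 6 2,4-dimethoxy-3,5-dimethylphenol
Product: 7 2-bromo-4,6-dimethoxy-3,5-dimethylphenol
Conditions: NBS, CH2Cl2, –78 °C → 0 °C
Reagents that add atoms: N-bromosuccinimide, O=C1CCC(=O)N1Br
Why: Electrophilic aromatic bromination at the single free ring position, which lies ortho to the hydroxyl group, should be faster than oxidation of the electron-rich ring in a dry solvent at low temperature.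

**Step 4**
Reactants: 7 2-bromo-4,6-dimethoxy-3,5-dimethylphenol
Product: 11 2,4-dimethoxy-3,5-dimethyl-6-(trimethylsilyl)phenyl trifluoromethanesulfonate, via aryl silyl ether 8 (not isolated), via aryllithium 9 (not isolated), via lithium silylphenoxide 10 (not isolated)
Conditions: HMDS, THF, 65 °C, then evaporate; n-BuLi, THF, –100 °C → –78 °C; Tf2O, –100 °C → rt
Reagents that add atoms: hexamethyldisilazane, C[Si](C)(C)N[Si](C)(C)C; trifluoromethanesulfonic anhydride, O=S(=O)(OS(=O)(=O)C(F)(F)F)C(F)(F)F
Why: O-silylation, bromine–lithium exchange and anionic 1,3-silyl migration from oxygen to carbon (retro-Brook rearrangement) give the ortho-silylphenoxide, which Tf2O sulfonylates on oxygen, the standard one-flask route to ortho-silylaryl triflates.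

**Step 5**
Reactants: 12 1-hexacosanol
Product: 13 hexacosanal
Conditions: PhI(OAc)2, TEMPO (10 mol %), CH2Cl2, 35 °C
Reagents that add atoms: none
Why: TEMPO-catalysed oxidation with PhI(OAc)2 as the terminal oxidant stops at the aldehyde for a primary aliphatic alcohol and tolerates the gentle warming needed to keep the C26 chain dissolved.

**Step 6**
Reactants: 13 hexacosanal
Product: 14 1,1-dibromoheptacos-1-ene
Conditions: CBr4, PPh3, CH2Cl2, 0 °C → rt
Reagents that add atoms: carbon tetrabromide, BrC(Br)(Br)Br
Why: First stage of the Corey–Fuchs sequence, a Wittig reaction of the unhindered aldehyde with the ylide Ph3P=CBr2 formed from PPh3 and CBr4.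

**Step 7**
Reactants: 14 1,1-dibromoheptacos-1-ene
Product: 16 octacos-2-ynoic acid, via lithium acetylide 15 (not isolated)
Conditions: n-BuLi (2.2 equiv), THF, –78 °C → 0 °C; CO2, –78 °C → rt; aq HCl
Reagents that add atoms: carbon dioxide, O=C=O
Why: Second stage of the Corey–Fuchs alkyne synthesis (bromine–lithium exchange, Fritsch–Buttenberg–Wiechell 1,2-shift and deprotonation by the second equivalent of n-BuLi) gives the lithium acetylide, which is carboxylated by CO2.

**Step 8**
Reactants: 11 2,4-dimethoxy-3,5-dimethyl-6-(trimethylsilyl)phenyl trifluoromethanesulfonate (1.5 equiv); 16 octacos-2-ynoic acid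
Product: 20 5,7-dimethoxy-6,8-dimethyl-2-pentacosyl-4H-chromen-4-one, via aryne 17 (not isolated), via benzoxetene adduct 18 (not isolated), via hydroxyaryl ynone 19 (not isolated)
Conditions: CsF (4 equiv), THF, 125 °C, sealed tube
Reagents that add atoms: none
Why: Fluoride attacks silicon in 11 and triflate leaves to give aryne 17 (C4a≡C8a); the caesium carboxylate of 16 adds through oxygen at C8a, the aryl anion at C4a attacks the carboxyl carbon to give the four-membered alkoxide 18, and this opens to the o-acylphenoxide 19, a net insertion into the acid C–O bond that forms C8a–O1 and C4a–C4. The phenoxide oxygen then adds to the ynone at C2 (oxa-Michael addition), which forms O1–C2 and, after protonation at C3, the pyranone ring. The closest known reaction type is the fluoride-mediated insertion of arynes into the C–O bond of carboxylic acids, which with alk-2-ynoic acids continues to chromones and flavones. The transient oxetene closes 4-exo-trig and reopens, the pyranone ring closes 6-endo-dig, and no stereocentre is formed. The step needs carboxylate attack at C8a and not C4a, which the C5 methoxy group beside C4a secures by stabilising negative charge at C4a inductively and distorting the aryne so that C8a is the more electrophilic terminus, outweighing the small steric bias of the C8 methyl group. It also needs acyl transfer to outrun protonation of the C4a anion by a second acid molecule, which heating in aprotic THF with the acid held as its caesium salt should favour.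

**Step 9**
Reactants: 20 5,7-dimethoxy-6,8-dimethyl-2-pentacosyl-4H-chromen-4-one
Product: 21 5,7-dihydroxy-6,8-dimethyl-2-pentacosyl-4H-chromen-4-one
Conditions: BBr3 (6 equiv), CH2Cl2, –78 °C → rt; then H2O
Reagents that add atoms: none
Why: Lewis-acid ether cleavage, in which BBr3 binds each methoxy oxygen and bromide removes the methyl group by SN2 (the C5 ether assisted by chelation to the C4 carbonyl, the C7 ether unhindered at its methyl carbon), should leave the chromone and the saturated chain untouched.

**Compound list**
1 | 2,6-dimethoxytoluene | COc1cccc(OC)c1C | starting material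
2 | (2,4-dimethoxy-3-methylphenyl)lithium | [Li]c1ccc(OC)c(C)c1OC | intermediate
3 | 1,3-dimethoxy-2,4-dimethylbenzene | COc1ccc(C)c(OC)c1C | intermediate
4 | (2,4-dimethoxy-3,5-dimethylphenyl)lithium | [Li]c1cc(C)c(OC)c(C)c1OC | intermediate
5 | dimethyl (2,4-dimethoxy-3,5-dimethylphenyl)boronate | COB(OC)c1cc(C)c(OC)c(C)c1OC | intermediate
6 | 2,4-dimethoxy-3,5-dimethylphenol | COc1c(C)c(OC)c(C)cc1O | intermediate
7 | 2-bromo-4,6-dimethoxy-3,5-dimethylphenol | COc1c(C)c(OC)c(C)c(Br)c1O | intermediate
8 | (2-bromo-4,6-dimethoxy-3,5-dimethylphenoxy)trimethylsilane | COc1c(C)c(OC)c(C)c(Br)c1O[Si](C)(C)C | intermediate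
9 | [3,5-dimethoxy-4,6-dimethyl-2-(trimethylsilyloxy)phenyl]lithium | [Li]c1c(C)c(OC)c(C)c(OC)c1O[Si](C)(C)C | intermediate
10 | lithium 2,4-dimethoxy-3,5-dimethyl-6-(trimethylsilyl)phenolate | [Li]Oc1c(OC)c(C)c(OC)c(C)c1[Si](C)(C)C | intermediate
11 | 2,4-dimethoxy-3,5-dimethyl-6-(trimethylsilyl)phenyl trifluoromethanesulfonate | COc1c(C)c(OC)c(C)c([Si](C)(C)C)c1OS(=O)(=O)C(F)(F)F | intermediate
12 | 1-hexacosanol | CCCCCCCCCCCCCCCCCCCCCCCCCCO | starting material
13 | hexacosanal | CCCCCCCCCCCCCCCCCCCCCCCCCC=O | intermediate
14 | 1,1-dibromoheptacos-1-ene | CCCCCCCCCCCCCCCCCCCCCCCCCC=C(Br)Br | intermediate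
15 | lithium heptacos-1-yn-1-ide | CCCCCCCCCCCCCCCCCCCCCCCCCC#C[Li] | intermediate
16 | octacos-2-ynoic acid | CCCCCCCCCCCCCCCCCCCCCCCCCC#CC(=O)O | intermediate
17 | 3,5-dimethoxy-4,6-dimethylbenzyne (1,2-didehydro-3,5-dimethoxy-4,6-dimethylbenzene) | COC1=C(C)C(OC)=C(C)C#C1 | intermediate
18 | 2-(heptacos-1-yn-1-yl)-3,5-dimethoxy-4,6-dimethyl-2H-1-benzoxet-2-ol (present as its caesium alkoxide, drawn neutral) | CCCCCCCCCCCCCCCCCCCCCCCCCC#CC1(O)Oc2c(C)c(OC)c(C)c(OC)c12 | intermediate
19 | 1-(2-hydroxy-4,6-dimethoxy-3,5-dimethylphenyl)octacos-2-yn-1-one (present as its caesium phenoxide, drawn neutral) | CCCCCCCCCCCCCCCCCCCCCCCCCC#CC(=O)c1c(O)c(C)c(OC)c(C)c1OC | intermediate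
20 | 5,7-dimethoxy-6,8-dimethyl-2-pentacosyl-4H-chromen-4-one | CCCCCCCCCCCCCCCCCCCCCCCCCc1cc(=O)c2c(OC)c(C)c(OC)c(C)c2o1 | intermediate
21 | 5,7-dihydroxy-6,8-dimethyl-2-pentacosyl-4H-chromen-4-one | CCCCCCCCCCCCCCCCCCCCCCCCCc1cc(=O)c2c(O)c(C)c(O)c(C)c2o1 | target

**Step count**
Total step count: 9 (steps 1–4 for the aryne precursor, steps 5–7 for the acid, steps 8 and 9 after the union).
Longest linear sequence: 6 steps (1, 2, 3, 4, 8, 9).

**Steps most likely to fail**

Step 8. Several processes could divert the key step:
- protonation of the C4a aryl anion before acyl transfer, which would stop at simple O-arylation of the acid;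
- carboxylate addition at the wrong aryne terminus;
- loss of CO2 from the alkynoate at 125 °C;
- 5-exo-dig closure of the phenoxide in place of the 6-endo-dig closure.

Fallback: this sets out from 11 and from lithium acetylide 15 (made from 14 as in step 7, without the CO2 quench) and avoids any acidic partner. Aryne 17 is generated from 11 with CsF in DMF, where it inserts into the formamide C=O bond with oxygen again going to C8a. Aqueous work-up hydrolyses the aminal and should give 2-hydroxy-4,6-dimethoxy-3,5-dimethylbenzaldehyde F1. Addition of 15 in THF at –78 °C → 0 °C (one extra equivalent serving as base for the phenol) should give racemic 2-(1-hydroxyoctacos-2-yn-1-yl)-3,5-dimethoxy-4,6-dimethylphenol F2. MnO2 in CH2Cl2 oxidises the benzylic propargylic alcohol to ynone 19, and Et2NH in EtOH closes the pyranone ring, so the route is rejoined at 20.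

Step 2. Deprotonation at a benzylic methyl group could compete with ring lithiation, and the electron-rich phenol could be oxidised further during the peroxide work-up.

Fallback: this sets out from 3. NBS in MeCN brominates the most activated ring position (ortho and para to the two methoxy groups) to give 1-bromo-2,4-dimethoxy-3,5-dimethylbenzene F3. Bromine–lithium exchange with n-BuLi in THF at –78 °C then gives aryllithium 4 at a fixed position. Borylation and oxidation as in step 2 rejoin the route at 6.

Step 4. On the fully substituted ring, n-BuLi could attack silicon in place of bromine, the silyl shift from oxygen to carbon could stay incomplete, and triflation of the hindered phenoxide could be slow.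

Fallback: this sets out from 6 and bypasses steps 3 and 4 by carbamate-directed ortho-metalation.
- Isopropyl isocyanate with Et3N in CH2Cl2 gives 2,4-dimethoxy-3,5-dimethylphenyl N-(propan-2-yl)carbamate F4.
- The N–H is silylated in the flask with TBSOTf/TMEDA in Et2O to 2,4-dimethoxy-3,5-dimethylphenyl N-(tert-butyldimethylsilyl)-N-(propan-2-yl)carbamate F5.
- F5 is lithiated at the free ring position with n-BuLi/TMEDA at –78 °C and quenched with TMSCl. Acidic work-up removes the N-silyl group to give 2,4-dimethoxy-3,5-dimethyl-6-(trimethylsilyl)phenyl N-(propan-2-yl)carbamate F6.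
- DBU and Et2NH in MeCN at 40 °C cleave the carbamate, and PhNTf2 triflates the released phenoxide, so the route is rejoined at 11.

**Further compounds**
F1 | step 8 | 2-hydroxy-4,6-dimethoxy-3,5-dimethylbenzaldehyde | O=Cc1c(O)c(C)c(OC)c(C)c1OC
F2 | step 8 | 2-(1-hydroxyoctacos-2-yn-1-yl)-3,5-dimethoxy-4,6-dimethylphenol (racemic) | CCCCCCCCCCCCCCCCCCCCCCCCCC#CC(O)c1c(O)c(C)c(OC)c(C)c1OC
F3 | step 2 | 1-bromo-2,4-dimethoxy-3,5-dimethylbenzene | COc1c(C)c(OC)c(C)cc1Br
F4 | step 4 | 2,4-dimethoxy-3,5-dimethylphenyl N-(propan-2-yl)carbamate | CC(C)NC(=O)Oc1cc(C)c(OC)c(C)c1OC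
F5 | step 4 | 2,4-dimethoxy-3,5-dimethylphenyl N-(tert-butyldimethylsilyl)-N-(propan-2-yl)carbamate | CC(C)N(C(=O)Oc1cc(C)c(OC)c(C)c1OC)[Si](C)(C)C(C)(C)C
F6 | step 4 | 2,4-dimethoxy-3,5-dimethyl-6-(trimethylsilyl)phenyl N-(propan-2-yl)carbamate | CC(C)NC(=O)Oc1c(OC)c(C)c(OC)c(C)c1[Si](C)(C)C
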